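**Strategy.** The carbocycle is cut at C8–C9 and C5–C6. C6–C7–C8–C10 of the cyclopentane ring corresponds to the γ, β, α and carboxyl carbons of an allenoate, and the C5–C9 ring-fusion bond to the enone of a pyranone made by dearomatising furfuryl alcohol. One phosphine-catalysed [3+2] annulation builds both bonds, the five-membered ring and the cis C5/C9 fusion, anti to the C1 acyloxy group, the only stereocentre set by resolution. The precursor is the (S)-6-acyloxy-2H-pyran-3(6H)-one that already carries the target's (S)-3-methylpentanoate, combined with tert-butyl buta-2,3-dienoate so that C10 can later be reduced without touching the acylal.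

Key step: step 5

Remark: iridoid numbering is used for all bicyclic compounds (C1 acylal carbon, O2, C3, C4, C5 and C9 ring fusion, C6–C8, C10 on C8, C11 on C4); β is the face of H5 and H9, and the target is 1S,5S,7S,8R,9S in this numbering.
Remark: species bound to a catalyst or to the Mitsunobu phosphorus reagent are treated in the Why lines and carry no number.

Step 1
Reactants: 1 furfuryl alcohol
Product: 2 6-hydroxy-2H-pyran-3(6H)-one (racemic lactol)
Conditions: NBS, NaHCO3, THF/H2O (4:1), 0 °C
Reagents that add atoms: water, O
Why: Achmatowicz rearrangement, in which oxidation of the furan at its 2- and 5-positions in water gives a hydroxy enedione that recloses to the six-membered lactol, whose anomeric centre stays racemic and mobile as the resolution in step 3 requires.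

Step 2
Reactants: 3 (S)-3-methylpentanoic acid (2 equiv)
Product: 4 (S)-3-methylpentanoic anhydride
Conditions: DCC (0.5 equiv), CH2Cl2, 0 °C to rt; filtration
Reagents that add atoms: none
Why: Carbodiimide dehydration of two acid molecules to the symmetric anhydride, with the stereocentre β to the carbonyl and therefore untouched.

Step 3
Reactants: 2 6-hydroxy-2H-pyran-3(6H)-one; 4 (S)-3-methylpentanoic anhydride
Product: 5 (S)-6-[(S)-3-methylpentanoyloxy]-2H-pyran-3(6H)-one
Conditions: benzotetramisole (5 mol %, antipode matched to 1S), i-Pr2NEt, CHCl3, −20 °C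
Reagents that add atoms: none
Why: Isothiourea-catalysed acyl transfer run as a dynamic kinetic resolution, in which the lactol epimerises through its open hydroxy enedione faster than it is acylated and the chiral acyl-isothiouronium esterifies one anomer to set C1 as S (the catalyst antipode is chosen for this sense, the low temperature suppresses amine-induced loss of carboxylate, and because the acyl group is homochiral the C1 epimer is a diastereomer that chromatography or crystallisation should remove).

Step 4
Reactants: 6 tert-butyl (triphenylphosphoranylidene)acetate; 7 acetyl chloride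
Product: 9 tert-butyl buta-2,3-dienoate, via ketene 8 (not isolated)
Conditions: Et3N, CH2Cl2, 0 °C to rt
Reagents that add atoms: none
Why: Wittig olefination of ketene, generated in the flask from acetyl chloride and Et3N, by the stabilised ylide should give the allenoate.

Step 5
Reactants: 5 (S)-6-[(S)-3-methylpentanoyloxy]-2H-pyran-3(6H)-one; 9 tert-butyl buta-2,3-dienoate (1.5 equiv, added slowly)
Product: 10 keto enoate: (1S,5S,9S) cis-fused cyclopenta[c]pyran-4-one with the C1 (S)-3-methylpentanoate cis to H9 and a C7=C8 bond carrying CO2t-Bu on C8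
Conditions: PPh3 (20 mol %), toluene, rt
Reagents that add atoms: none
Why: PPh3 adds to the central allene carbon to give a phosphonium dienolate whose α-carbon (C8) undergoes Michael addition to C9 of the enone, the resulting C5 enolate closes on the terminal carbon (C6) of the vinylphosphonium, and a 1,2-proton shift from C8 followed by loss of PPh3 leaves the C7=C8 enoate. This is the Lu phosphine-catalysed allenoate–enone [3+2] annulation, a reaction type established for cyclic enones including 6-acyloxy pyranones. The cyclopentene ring closes by formal 5-endo-trig attack of the enolate on the vinylphosphonium, the second bond of a stepwise dipolar cycloaddition. C9 is set by approach of the zwitterion anti to the pseudoaxial C1 acyloxy group (anomeric effect), and C5 follows because the three-carbon bridge can span C9 and C5 only on one face, which gives the cis fusion. The step needs α- over γ-regioselectivity and tolerance of the base-sensitive acylal: the bulky tert-butyl ester and the enone polarisation favour bonding of the ester-bearing carbon to C9, and PPh3 is too weak a base to enolise C3 and expel the carboxylate.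

Step 6
Reactants: 10 keto enoate
Product: 12 enol triflate: as 10 but with C3=C4 and OSO2CF3 on C4 (1S,5S,9S), via potassium enolate 11 (not isolated)
Conditions: KN(SiMe3)2 (1.05 equiv), THF, −78 °C; then PhNTf2, −78 to −40 °C; NH4Cl quench
Reagents that add atoms: N-phenylbis(trifluoromethanesulfonimide), O=S(=O)(N(c1ccccc1)S(=O)(=O)C(F)(F)F)C(F)(F)F
Why: Regioselective enolate O-triflation, in which the hindered amide base removes a C3 methylene proton (more accessible than the C5 ring-fusion methine and acidified by O2) and the enolate is sulfonylated on oxygen, so that C5 and C9 are not touched.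

Step 7
Reactants: 12 enol triflate
Product: 13 enoic acid: as 12 with CO2H on C8
Conditions: TFA/CH2Cl2 (1:4), 0 °C to rt
Reagents that add atoms: none
Why: Acidolysis of the tert-butyl ester by the E1 route with loss of isobutene, while the acylal and the triflyloxy enol ether, whose ring oxygen is conjugated to an electron-poor alkene, should resist ionisation at this acidity.

Step 8
Reactants: 13 enoic acid
Product: 15 allylic alcohol: as 12 with CH2OH (C10) on C8, via mixed carbonic anhydride 14 (not isolated)
Conditions: i-BuOCOCl, N-methylmorpholine, THF, −15 °C; then NaBH4, H2O, −15 to 0 °C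
Reagents that add atoms: none
Why: Chemoselective reduction of a carboxylic acid through its mixed carbonic anhydride, which borohydride attacks at the acyl carbon far faster than the acylal ester or the vinyl triflate, giving the allylic alcohol by 1,2-reduction.

Step 9
Reactants: 15 allylic alcohol
Product: 16 β-epoxy alcohol: (1S,5S,7S,8S,9S) with the 7,8-epoxide on the face of H5 and H9 and CH2OH on C8
Conditions: VO(acac)2 (5 mol %), t-BuOOH (decane solution), CH2Cl2, 0 °C to rt
Reagents that add atoms: tert-butyl hydroperoxide, CC(C)(C)OO
Why: Hydroxyl-directed vanadium-catalysed epoxidation (Sharpless type) acts only on the allylic alcohol alkene and should deliver oxygen to the convex β-face, away from the pyran ring, which fixes C7–O as in the target and places C8–O in the configuration that step 11 inverts.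

Step 10
Reactants: 16 β-epoxy alcohol; 17 p-coumaric acid
Product: 18 epoxy coumarate: 16 esterified at O10 with (E)-4-hydroxycinnamic acid and free phenol
Conditions: PPh3, DIAD, THF, 0 °C to rt
Reagents that add atoms: none
Why: Mitsunobu esterification, in which the carboxylic acid, far more acidic than the phenol, is the pronucleophile that displaces the activated primary C10 oxygen in an SN2 reaction, so that no phenol protection is needed and no stereocentre is touched.

Step 11
Reactants: 18 epoxy coumarate
Product: 21 diol monoester triflate: (1S,5S,7S,8R,9S) with 7β-OH and 8α-OH and the (E)-p-coumarate on O10 and OSO2CF3 on C4, via dioxolanylium borate zwitterion 19 (not isolated), via hemiorthoester 20 (not isolated)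
Conditions: BF3·OEt2 (1.1 equiv), CH2Cl2, −78 to −40 °C; then sat. aq. NaHCO3/THF, 0 °C to rt
Reagents that add atoms: water, O
Why: Anchimerically assisted epoxide opening, in which the carbonyl oxygen of the C10 ester attacks the activated epoxide at the tertiary C8 from the rear (5-exo, hence inversion to 8α-O) to give a spirocyclic dioxolan-2-ylium ion, water adds to its cationic carbon, and the hemiorthoester collapses reversibly to the thermodynamically preferred primary C10 ester beside the free trans-7,8-diol.

Step 12
Reactants: 21 diol monoester triflate; 22 (tributylstannyl)methanol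
Product: 23 target CNP0241834.1
Conditions: Pd(PPh3)4 (10 mol %), LiCl, 1,4-dioxane, 80 °C
Reagents that add atoms: none
Why: Stille coupling (Migita–Kosugi–Stille hydroxymethylation), in which oxidative addition of the enol triflate to zerovalent palladium, chloride-assisted transfer of the hydroxymethyl group from tin and reductive elimination place C11 on C4 with the C3=C4 bond fixed, under neutral conditions that free hydroxyls, the phenol and the three esters should tolerate.

**Compound list**

1 | furfuryl alcohol | OCc1ccco1 | starting material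
2 | 6-hydroxy-2H-pyran-3(6H)-one (racemic lactol) | OC1OCC(=O)C=C1 | intermediate
3 | (S)-3-methylpentanoic acid | CC[C@H](C)CC(=O)O | starting material
4 | (S)-3-methylpentanoic anhydride | CC[C@H](C)CC(=O)OC(=O)C[C@@H](C)CC | intermediate
5 | (S)-6-[(S)-3-methylpentanoyloxy]-2H-pyran-3(6H)-one | CC[C@H](C)CC(=O)O[C@@H]1OCC(=O)C=C1 | intermediate
6 | tert-butyl (triphenylphosphoranylidene)acetate | CC(C)(C)OC(=O)C=P(c1ccccc1)(c1ccccc1)c1ccccc1 | starting material
7 | acetyl chloride | CC(Cl)=O | starting material
8 | ketene | C=C=O | intermediate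
9 | tert-butyl buta-2,3-dienoate | C=C=CC(=O)OC(C)(C)C | intermediate
10 | keto enoate, (1S,5S,9S) cis-fused cyclopenta[c]pyran-4-one, C1 (S)-3-methylpentanoate cis to H9, C7=C8 with CO2t-Bu on C8 | CC[C@H](C)CC(=O)O[C@@H]1OCC(=O)[C@H]2CC=C(C(=O)OC(C)(C)C)[C@@H]12 | intermediate
11 | potassium C3=C4 enolate of 10 | CC[C@H](C)CC(=O)O[C@@H]1OC=C([O-])[C@H]2CC=C(C(=O)OC(C)(C)C)[C@@H]12.[K+] | intermediate
12 | enol triflate, C3=C4 with OSO2CF3 on C4, (1S,5S,9S) | CC[C@H](C)CC(=O)O[C@@H]1OC=C(OS(=O)(=O)C(F)(F)F)[C@H]2CC=C(C(=O)OC(C)(C)C)[C@@H]12 | intermediate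
13 | enoic acid, CO2H on C8 | CC[C@H](C)CC(=O)O[C@@H]1OC=C(OS(=O)(=O)C(F)(F)F)[C@H]2CC=C(C(=O)O)[C@@H]12 | intermediate
14 | mixed isobutyl carbonic anhydride of 13 | CC[C@H](C)CC(=O)O[C@@H]1OC=C(OS(=O)(=O)C(F)(F)F)[C@H]2CC=C(C(=O)OC(=O)OCC(C)C)[C@@H]12 | intermediate
15 | allylic alcohol, CH2OH (C10) on C8 | CC[C@H](C)CC(=O)O[C@@H]1OC=C(OS(=O)(=O)C(F)(F)F)[C@H]2CC=C(CO)[C@@H]12 | intermediate
16 | β-epoxy alcohol, (1S,5S,7S,8S,9S), epoxide on the face of H5/H9 | CC[C@H](C)CC(=O)O[C@@H]1OC=C(OS(=O)(=O)C(F)(F)F)[C@H]2C[C@@H]3O[C@]3(CO)[C@@H]12 | intermediate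
17 | p-coumaric acid | O=C(O)/C=C/c1ccc(O)cc1 | starting material
18 | epoxy coumarate, O10 (E)-4-hydroxycinnamate of 16 | CC[C@H](C)CC(=O)O[C@@H]1OC=C(OS(=O)(=O)C(F)(F)F)[C@H]2C[C@@H]3O[C@]3(COC(=O)/C=C/c4ccc(O)cc4)[C@@H]12 | intermediate
19 | dioxolanylium borate zwitterion, spiro 1,3-dioxolan-2-ylium across C8/C10 (C8–O α) with 2-[(E)-4-hydroxystyryl], C7β–O–BF3 | CC[C@H](C)CC(=O)O[C@@H]1OC=C(OS(=O)(=O)C(F)(F)F)[C@H]2C[C@H](O[B-](F)(F)F)[C@]3(CO[C+](/C=C/c4ccc(O)cc4)O3)[C@@H]12 | intermediate
20 | hemiorthoester, 2-hydroxy-1,3-dioxolane form of 19 with free 7β-OH | CC[C@H](C)CC(=O)O[C@@H]1OC=C(OS(=O)(=O)C(F)(F)F)[C@H]2C[C@H](O)[C@]3(COC(O)(/C=C/c4ccc(O)cc4)O3)[C@@H]12 | intermediate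
21 | diol monoester triflate, (1S,5S,7S,8R,9S), 7β-OH, 8α-OH, O10 (E)-p-coumarate, C4 OSO2CF3 | CC[C@H](C)CC(=O)O[C@@H]1OC=C(OS(=O)(=O)C(F)(F)F)[C@H]2C[C@H](O)[C@](O)(COC(=O)/C=C/c3ccc(O)cc3)[C@@H]12 | intermediate
22 | (tributylstannyl)methanol | CCCC[Sn](CO)(CCCC)CCCC | starting material
23 | CNP0241834.1, (1S,5S,7S,8R,9S) | CC[C@H](C)CC(=O)O[C@@H]1OC=C(CO)[C@H]2C[C@H](O)[C@](O)(COC(=O)/C=C/c3ccc(O)cc3)[C@@H]12 | target

**Step count.** Total: 12 steps. Longest linear sequence: 10 steps (1, 3, 5, 6, 7, 8, 9, 10, 11, 12) from furfuryl alcohol; steps 2 and 4 are side branches.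

**Steps most likely to fail**

Step 6. Deprotonation could occur at the C5 ring-fusion methine instead of C3, or proton exchange could epimerise C5, so that the triflate forms on the wrong side of the ketone. Fallback: from 10, soft enolisation under equilibrating conditions (TBSOTf, Et3N, CH2Cl2, 0 °C) should give the thermodynamic enol ether, the C3=C4 tert-butyldimethylsilyl enol ether F1, whose double bond is conjugated with O2 and avoids the ring fusion. Fluoride-triggered triflation (CsF, PhNTf2, DME, rt) then converts it regiospecifically into enol triflate 12.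

Step 11. The Lewis acid could instead induce a hydride shift in the epoxide, ionise the C1 acylal, or leave the acyl group stranded on the tertiary O8; attack of the ester at C7 through a six-membered ion would give the wrong trans-diol. Fallback: separate hydration from esterification. From epoxy alcohol 16, acid-catalysed hydration (HClO4 cat., THF/H2O, 0 °C), in which water opens the protonated epoxide at the tertiary C8 with inversion, should give the 7β,8α,10-triol F2. In parallel, 17 is silylated (TBSCl, imidazole, DMF) to the bis-silyl derivative F3, whose silyl ester is hydrolysed (AcOH/THF/H2O) to (E)-4-(tert-butyldimethylsilyloxy)cinnamic acid F4. Carbodiimide esterification of the primary hydroxyl of F2 with F4 (EDC·HCl, DMAP, CH2Cl2, 0 °C) gives the silyl-protected monoester F5, and HF·pyridine (THF/pyridine, 0 °C) removes the aryl silyl ether to rejoin the route at 21.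

Step 12. Transfer of the sp3 hydroxymethyl group from tin may be slow at the temperature the acylal and the allylic enol ether tolerate, which would lead to protodetriflation or thermal decomposition. Fallback: bring in C11 at the aldehyde level. From 21, palladium-catalysed formylation (Pd(PPh3)4, CO 1 atm, Bu3SnH added slowly, LiCl, THF, 50 °C), where fast hydride transfer to the acylpalladium intermediate replaces the slow alkyl transfer, should give the C4 carbaldehyde F6, a vinylogous formate. Luche reduction (NaBH4, CeCl3·7H2O, MeOH, −78 °C) should reduce only the aldehyde and deliver 23.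

Further compounds
F1 | step 6 | C3=C4 tert-butyldimethylsilyl enol ether of 10, (1S,5S,9S) | CC[C@H](C)CC(=O)O[C@@H]1OC=C(O[Si](C)(C)C(C)(C)C)[C@H]2CC=C(C(=O)OC(C)(C)C)[C@@H]12
F2 | step 11 | 7β,8α,10-triol enol triflate, (1S,5S,7S,8R,9S) | CC[C@H](C)CC(=O)O[C@@H]1OC=C(OS(=O)(=O)C(F)(F)F)[C@H]2C[C@H](O)[C@](O)(CO)[C@@H]12
F3 | step 11 | tert-butyldimethylsilyl (E)-4-(tert-butyldimethylsilyloxy)cinnamate | CC(C)(C)[Si](C)(C)OC(=O)/C=C/c1ccc(O[Si](C)(C)C(C)(C)C)cc1
F4 | step 11 | (E)-4-(tert-butyldimethylsilyloxy)cinnamic acid | O=C(O)/C=C/c1ccc(O[Si](C)(C)C(C)(C)C)cc1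
F5 | step 11 | O10 (E)-4-(tert-butyldimethylsilyloxy)cinnamate of F2 | CC[C@H](C)CC(=O)O[C@@H]1OC=C(OS(=O)(=O)C(F)(F)F)[C@H]2C[C@H](O)[C@](O)(COC(=O)/C=C/c3ccc(O[Si](C)(C)C(C)(C)C)cc3)[C@@H]12
F6 | step 12 | C4 carbaldehyde (C11 aldehyde) analogue of 23 | CC[C@H](C)CC(=O)O[C@@H]1OC=C(C=O)[C@H]2C[C@H](O)[C@](O)(COC(=O)/C=C/c3ccc(O)cc3)[C@@H]12
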